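## Retrosynthetic overview

- Target ⇒ its bis(O-benzyl) ether; the phenols are freed last by hydrogenolysis.
- Tetrahydrofuran ring ⇒ C9–O–C9′ ether bond closed on the open-chain tetraol between its two primary carbinols, with the benzylic C–O bonds untouched (key bond; the only ring of the target, formed last).
- Tetraol ⇒ LiAlH4 reduction of a trans-3,4-disubstituted γ-butyrolactone, whose C8′–C7′ bond comes from an anti-aldol of the lactone boron enolate with O-benzylvanillin.
- β-(Hydroxybenzyl) lactone ⇒ Evans syn-aldol of a succinate imide with O-benzylvanillin (sets C7 and C8), then reductive auxiliary removal and translactonisation.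
- Ring order: aryl paraconic lactone (temporary) → γ-lactone of the primary carbinol (temporary) → tetrahydrofuran.

Assumption: lignan numbering is used (C7/C7′ benzylic carbinol carbons, C8/C8′ ring CH, C9/C9′ ring CH2); the target is (7S,8R,8′R,7′R), i.e. one syn and one anti arm on a trans ring.

## Route

Step 1
Reactants: 1 (S)-4-benzyloxazolidin-2-one; 2 methyl 4-chloro-4-oxobutanoate
Product: 3 methyl 4-[(4S)-4-benzyl-2-oxooxazolidin-3-yl]-4-oxobutanoate
Conditions: Et3N (1.5 equiv), 4-(dimethylamino)pyridine (10 mol %), CH2Cl2, 0 °C → rt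
Reagents that add atoms: none
Why: N-acylation of the oxazolidinone by the acid chloride (nucleophilic acyl substitution under acyl-transfer catalysis) installs the auxiliary that controls C7 and C8.

Step 2
Reactants: 3 methyl 4-[(4S)-4-benzyl-2-oxooxazolidin-3-yl]-4-oxobutanoate; 4 4-benzyloxy-3-methoxybenzaldehyde
Product: 7 (4S)-4-benzyl-3-{[(2S,3S)-2-(4-benzyloxy-3-methoxyphenyl)-5-oxotetrahydrofuran-3-yl]carbonyl}oxazolidin-2-one, via Z-boron enolate 5 (not isolated), via open-chain syn-aldol 6 (not isolated)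
Conditions: Bu2BOTf (1.1 equiv), iPr2NEt (1.3 equiv), CH2Cl2, −78 → 0 °C; then 4, −78 °C → rt; pH 7 buffer, MeOH, H2O2, 0 °C
Reagents that add atoms: none
Why: Evans syn-aldol through the chair (Zimmerman–Traxler) transition state of the Z-dibutylboron enolate, with the (S)-benzyl auxiliary fixing the enolate face, sets C7 (S) and C8 as the syn pair; the aldolate then closes onto the methyl ester (lactonisation) to the trans aryl paraconic imide.

Step 3
Reactants: 7 (4S)-4-benzyl-3-{[(2S,3S)-2-(4-benzyloxy-3-methoxyphenyl)-5-oxotetrahydrofuran-3-yl]carbonyl}oxazolidin-2-one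
Product: 9 (4R)-4-[(S)-(4-benzyloxy-3-methoxyphenyl)(hydroxy)methyl]dihydrofuran-2(3H)-one, via hydroxymethyl paraconic lactone 8 (not isolated)
Conditions: NaBH4 (4 equiv), THF/H2O 4:1, 0 °C → rt; then K2CO3 (0.2 equiv), MeOH, rt; NH4Cl
Reagents that add atoms: none
Why: Borohydride cleavage of the N-acyloxazolidinone gives the primary alcohol and returns auxiliary 1, and base-mediated translactonisation (intramolecular acyl migration) then moves the lactone to the less hindered primary carbinol, which is the more stable ester; no stereocentre is touched.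

Step 4
Reactants: 9 (4R)-4-[(S)-(4-benzyloxy-3-methoxyphenyl)(hydroxy)methyl]dihydrofuran-2(3H)-one; 4 4-benzyloxy-3-methoxybenzaldehyde
Product: 11 (3S,4R)-3-[(R)-(4-benzyloxy-3-methoxyphenyl)(hydroxy)methyl]-4-[(S)-(4-benzyloxy-3-methoxyphenyl)(hydroxy)methyl]dihydrofuran-2(3H)-one, via boron enolate O-borinate 10 (not isolated)
Conditions: dicyclohexylboron triflate (Chx2BOTf, 2.3 equiv), Et3N (3 equiv), CH2Cl2, −78 °C; then 4 (1.3 equiv), −78 → 0 °C; pH 7 buffer, MeOH, H2O2, 0 °C
Reagents that add atoms: none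
Why: Boron-mediated anti-aldol: the free OH is masked in situ as its borinate, the ring-locked E(O) lactone boron enolate reacts through a chair transition state to give the anti (7′R) carbinol, and the aldehyde adds anti to the C8 substituent so that the two arms are trans.

Step 5
Reactants: 11 (3S,4R)-3-[(R)-(4-benzyloxy-3-methoxyphenyl)(hydroxy)methyl]-4-[(S)-(4-benzyloxy-3-methoxyphenyl)(hydroxy)methyl]dihydrofuran-2(3H)-one
Product: 12 (1S,2R,3R,4R)-1,4-bis(4-benzyloxy-3-methoxyphenyl)-2,3-bis(hydroxymethyl)butane-1,4-diol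
Conditions: LiAlH4 (3 equiv), THF, 0 °C → rt; Rochelle salt work-up
Reagents that add atoms: none
Why: Hydride reduction of the lactone to the 1,4-diol gives the tetraol without affecting the four stereocentres, the benzyl ethers or the benzylic alcohols.

Step 6
Reactants: 12 (1S,2R,3R,4R)-1,4-bis(4-benzyloxy-3-methoxyphenyl)-2,3-bis(hydroxymethyl)butane-1,4-diol
Product: 15 (S)-(4-benzyloxy-3-methoxyphenyl){(3R,4R)-4-[(R)-(4-benzyloxy-3-methoxyphenyl)(hydroxy)methyl]tetrahydrofuran-3-yl}methanol, via C9 monotosylate 13 (not isolated), via C9′ monotosylate 14 (not isolated)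
Conditions: 2-aminoethyl diphenylborinate (Ph2BOCH2CH2NH2, 10 mol %), TsCl (1.05 equiv, slow addition), iPr2NEt (3 equiv), MeCN, 0 °C → rt, then 45 °C
Reagents that add atoms: none
Why: Proposed new method: a borinic-acid-catalysed tandem site-selective sulfonylation/cycloetherification, in which the diarylborinate binds each 1,3-diol unit (benzylic OH plus CH2OH) as a tetracoordinate six-membered borinate that activates only its less hindered primary oxygen, so the first turnover tosylates one CH2OH and the second delivers the primary oxygen of the other borinate onto that CH2OTs by 5-exo-tet SN2 to close the tetrahydrofuran; no benzylic C–O bond is made or broken, so all four stereocentres are retained and benzylic O-alkylation (2-aryl tetrahydrofuran) or benzylic ionisation (furofuran) is avoided; the closest known reaction types are borinic-acid-catalysed regioselective monosulfonylation and O-alkylation of diols and the classical TsCl cyclodehydration of 1,4-diols.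

Step 7
Reactants: 15 (S)-(4-benzyloxy-3-methoxyphenyl){(3R,4R)-4-[(R)-(4-benzyloxy-3-methoxyphenyl)(hydroxy)methyl]tetrahydrofuran-3-yl}methanol
Product: 16 (S)-(4-hydroxy-3-methoxyphenyl){(3R,4R)-4-[(R)-hydroxy(4-hydroxy-3-methoxyphenyl)methyl]tetrahydrofuran-3-yl}methanol
Conditions: H2 (1 atm), Pd/C (10 wt % palladium on carbon), EtOAc, rt, stopped after uptake of 2 equiv H2
Reagents that add atoms: none
Why: Catalytic hydrogenolysis of the two aryl benzyl ethers is much faster in neutral EtOAc than hydrogenolysis of the secondary benzylic alcohols, so the phenols are freed without loss of the carbinol stereocentres.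

## Compound list

1 | (S)-4-benzyloxazolidin-2-one | O=C1N[C@@H](Cc2ccccc2)CO1 | starting material
2 | methyl 4-chloro-4-oxobutanoate | COC(=O)CCC(=O)Cl | starting material
3 | methyl 4-[(4S)-4-benzyl-2-oxooxazolidin-3-yl]-4-oxobutanoate | COC(=O)CCC(=O)N1[C@@H](Cc2ccccc2)COC1=O | intermediate
4 | 4-benzyloxy-3-methoxybenzaldehyde (O-benzylvanillin) | COc1cc(C=O)ccc1OCc1ccccc1 | starting material
5 | Z-dibutylboron enolate of 3 (formed in situ) | COC(=O)C/C=C(\OB(CCCC)CCCC)N1[C@@H](Cc2ccccc2)COC1=O | intermediate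
6 | methyl (3S,4S)-3-{[(4S)-4-benzyl-2-oxooxazolidin-3-yl]carbonyl}-4-(4-benzyloxy-3-methoxyphenyl)-4-hydroxybutanoate (open-chain syn-aldol, formed in situ as its boron aldolate) | COC(=O)C[C@@H]([C@H](O)c1ccc(OCc2ccccc2)c(OC)c1)C(=O)N1[C@@H](Cc2ccccc2)COC1=O | intermediate
7 | (4S)-4-benzyl-3-{[(2S,3S)-2-(4-benzyloxy-3-methoxyphenyl)-5-oxotetrahydrofuran-3-yl]carbonyl}oxazolidin-2-one | O=C1C[C@H](C(=O)N2[C@@H](Cc3ccccc3)COC2=O)[C@@H](c2ccc(OCc3ccccc3)c(OC)c2)O1 | intermediate
8 | (4R,5S)-5-(4-benzyloxy-3-methoxyphenyl)-4-(hydroxymethyl)dihydrofuran-2(3H)-one (formed in situ) | O=C1C[C@H](CO)[C@@H](c2ccc(OCc3ccccc3)c(OC)c2)O1 | intermediate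
9 | (4R)-4-[(S)-(4-benzyloxy-3-methoxyphenyl)(hydroxy)methyl]dihydrofuran-2(3H)-one | O=C1C[C@@H]([C@H](O)c2ccc(OCc3ccccc3)c(OC)c2)CO1 | intermediate
10 | dicyclohexylboron enolate of 9 with the C7 oxygen as its dicyclohexylborinate (formed in situ) | C1CCC(CC1)B(C1CCCCC1)OC1=C[C@@H]([C@H](OB(C2CCCCC2)C2CCCCC2)c2ccc(OCc3ccccc3)c(OC)c2)CO1 | intermediate
11 | (3S,4R)-3-[(R)-(4-benzyloxy-3-methoxyphenyl)(hydroxy)methyl]-4-[(S)-(4-benzyloxy-3-methoxyphenyl)(hydroxy)methyl]dihydrofuran-2(3H)-one | O=C1[C@H]([C@@H](O)c2ccc(OCc3ccccc3)c(OC)c2)[C@@H]([C@H](O)c2ccc(OCc3ccccc3)c(OC)c2)CO1 | intermediate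
12 | (1S,2R,3R,4R)-1,4-bis(4-benzyloxy-3-methoxyphenyl)-2,3-bis(hydroxymethyl)butane-1,4-diol | COc1cc([C@@H](O)[C@@H](CO)[C@H](CO)[C@@H](O)c2ccc(OCc3ccccc3)c(OC)c2)ccc1OCc1ccccc1 | intermediate
13 | mono-4-methylbenzenesulfonate of 12 at C9 (CH2O on C8, next to the 7S carbinol; formed in situ) | COc1cc([C@@H](O)[C@@H](COS(=O)(=O)c2ccc(C)cc2)[C@H](CO)[C@@H](O)c2ccc(OCc3ccccc3)c(OC)c2)ccc1OCc1ccccc1 | intermediate
14 | mono-4-methylbenzenesulfonate of 12 at C9′ (CH2O on C8′, next to the 7′R carbinol; formed in situ) | COc1cc([C@@H](O)[C@@H](CO)[C@H](COS(=O)(=O)c2ccc(C)cc2)[C@@H](O)c2ccc(OCc3ccccc3)c(OC)c2)ccc1OCc1ccccc1 | intermediate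
15 | (S)-(4-benzyloxy-3-methoxyphenyl){(3R,4R)-4-[(R)-(4-benzyloxy-3-methoxyphenyl)(hydroxy)methyl]tetrahydrofuran-3-yl}methanol | COc1cc([C@@H](O)[C@H]2COC[C@@H]2[C@@H](O)c2ccc(OCc3ccccc3)c(OC)c2)ccc1OCc1ccccc1 | intermediate
16 | (S)-(4-hydroxy-3-methoxyphenyl){(3R,4R)-4-[(R)-hydroxy(4-hydroxy-3-methoxyphenyl)methyl]tetrahydrofuran-3-yl}methanol | COc1cc([C@@H](O)[C@H]2COC[C@@H]2[C@@H](O)c2ccc(O)c(OC)c2)ccc1O | target

## Step count and risks

Total steps: 7. Longest linear sequence: 7 (from 1 and 2).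

The three steps most likely to fail:

Step 6 is the proposed new method. The risks are over-tosylation and closure through a benzylic oxygen. The fallback uses known chemistry, sets out from 11 and returns at 15. Both benzylic hydroxyls of 11 are silylated (TBSOTf, 2,6-lutidine, CH2Cl2) to give (3S,4R)-3-[(R)-(4-benzyloxy-3-methoxyphenyl)(tert-butyldimethylsilyloxy)methyl]-4-[(S)-(4-benzyloxy-3-methoxyphenyl)(tert-butyldimethylsilyloxy)methyl]dihydrofuran-2(3H)-one F5. LiAlH4 reduction gives (1S,2R,3R,4R)-1,4-bis(4-benzyloxy-3-methoxyphenyl)-1,4-bis(tert-butyldimethylsilyloxy)-2,3-bis(hydroxymethyl)butane F6, in which only the two primary hydroxyls are free. A classical Mitsunobu cyclodehydration (PPh3, DIAD, THF) then gives the bis-silylated tetrahydrofuran (3R,4R)-3-[(S)-(4-benzyloxy-3-methoxyphenyl)(tert-butyldimethylsilyloxy)methyl]-4-[(R)-(4-benzyloxy-3-methoxyphenyl)(tert-butyldimethylsilyloxy)methyl]tetrahydrofuran F7. Bu4NF in THF removes both silyl groups to give 15.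

Step 4 may give incomplete anti selectivity at C7′ or sluggish boron enolisation of the lactone. The fallback sets out from 9 and returns at 11. Compound 9 is silylated (TBSOTf, 2,6-lutidine) to (4R)-4-[(S)-(4-benzyloxy-3-methoxyphenyl)(tert-butyldimethylsilyloxy)methyl]dihydrofuran-2(3H)-one F2. Its lithium enolate (LiN(SiMe3)2, 2.2 equiv, THF, −78 °C) is C-acylated with 4-benzyloxy-3-methoxybenzoyl chloride to give the trans β-keto lactone (3S,4R)-3-(4-benzyloxy-3-methoxybenzoyl)-4-[(S)-(4-benzyloxy-3-methoxyphenyl)(tert-butyldimethylsilyloxy)methyl]dihydrofuran-2(3H)-one F3, whose epimerisable α-carbon settles trans. Asymmetric transfer hydrogenation with RuCl(p-cymene)[(R,R)-TsDPEN] in HCO2H/Et3N sets the 7′R carbinol under catalyst control and gives (3S,4R)-3-[(R)-(4-benzyloxy-3-methoxyphenyl)(hydroxy)methyl]-4-[(S)-(4-benzyloxy-3-methoxyphenyl)(tert-butyldimethylsilyloxy)methyl]dihydrofuran-2(3H)-one F4. Bu4NF buffered with AcOH then gives 11.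

Step 3 depends on the translactonisation equilibrium favouring the primary-carbinol lactone; any remaining 8 would later give the wrong C8′ series. The fallback sets out from 7 and returns at 9. After NaBH4 reduction, LiOH in the same pot opens the lactone to (3R,4S)-4-(4-benzyloxy-3-methoxyphenyl)-4-hydroxy-3-(hydroxymethyl)butanoic acid F1, which is liberated cold at pH 4–5 and used at once. Mitsunobu lactonisation (PPh3, DIAD, THF, 0 °C) activates the primary carbinol selectively, and the carboxylate closes by SN2 at C9 to give 9 irreversibly under kinetic control.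

## Further compounds

F1 | step 3 | (3R,4S)-4-(4-benzyloxy-3-methoxyphenyl)-4-hydroxy-3-(hydroxymethyl)butanoic acid | OC(=O)C[C@@H]([C@H](O)c1ccc(OCc2ccccc2)c(OC)c1)CO
F2 | step 4 | (4R)-4-[(S)-(4-benzyloxy-3-methoxyphenyl)(tert-butyldimethylsilyloxy)methyl]dihydrofuran-2(3H)-one | O=C1C[C@@H]([C@H](O[Si](C)(C)C(C)(C)C)c2ccc(OCc3ccccc3)c(OC)c2)CO1
F3 | step 4 | (3S,4R)-3-(4-benzyloxy-3-methoxybenzoyl)-4-[(S)-(4-benzyloxy-3-methoxyphenyl)(tert-butyldimethylsilyloxy)methyl]dihydrofuran-2(3H)-one | O=C1[C@H](C(=O)c2ccc(OCc3ccccc3)c(OC)c2)[C@@H]([C@H](O[Si](C)(C)C(C)(C)C)c2ccc(OCc3ccccc3)c(OC)c2)CO1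
F4 | step 4 | (3S,4R)-3-[(R)-(4-benzyloxy-3-methoxyphenyl)(hydroxy)methyl]-4-[(S)-(4-benzyloxy-3-methoxyphenyl)(tert-butyldimethylsilyloxy)methyl]dihydrofuran-2(3H)-one | O=C1[C@H]([C@@H](O)c2ccc(OCc3ccccc3)c(OC)c2)[C@@H]([C@H](O[Si](C)(C)C(C)(C)C)c2ccc(OCc3ccccc3)c(OC)c2)CO1
F5 | step 6 | (3S,4R)-3-[(R)-(4-benzyloxy-3-methoxyphenyl)(tert-butyldimethylsilyloxy)methyl]-4-[(S)-(4-benzyloxy-3-methoxyphenyl)(tert-butyldimethylsilyloxy)methyl]dihydrofuran-2(3H)-one | O=C1[C@H]([C@@H](O[Si](C)(C)C(C)(C)C)c2ccc(OCc3ccccc3)c(OC)c2)[C@@H]([C@H](O[Si](C)(C)C(C)(C)C)c2ccc(OCc3ccccc3)c(OC)c2)CO1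
F6 | step 6 | (1S,2R,3R,4R)-1,4-bis(4-benzyloxy-3-methoxyphenyl)-1,4-bis(tert-butyldimethylsilyloxy)-2,3-bis(hydroxymethyl)butane | COc1cc([C@@H](O[Si](C)(C)C(C)(C)C)[C@@H](CO)[C@H](CO)[C@@H](O[Si](C)(C)C(C)(C)C)c2ccc(OCc3ccccc3)c(OC)c2)ccc1OCc1ccccc1
F7 | step 6 | (3R,4R)-3-[(S)-(4-benzyloxy-3-methoxyphenyl)(tert-butyldimethylsilyloxy)methyl]-4-[(R)-(4-benzyloxy-3-methoxyphenyl)(tert-butyldimethylsilyloxy)methyl]tetrahydrofuran | COc1cc([C@@H](O[Si](C)(C)C(C)(C)C)[C@H]2COC[C@@H]2[C@@H](O[Si](C)(C)C(C)(C)C)c2ccc(OCc3ccccc3)c(OC)c2)ccc1OCc1ccccc1
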